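**Retrosynthetic overview**
1. Target ⇐ removal of four MOM groups ⇐ C8–CH2 bond by Negishi coupling of (S)-lavandulylzinc iodide (centre set by Evans dienolate alkylation) with an 8-iodoflavanone ⇐ ipso-iodination of an 8-trimethylsilyl flavanone.
2. Ring C ⇐ aryne annulation: a 3,5-bis(MOMO)-6-silylbenzyne (ring A) and the silyl ether of an (S)-β-hydroxy ester (ring B plus C2, C3, C4). O1–C8a forms first, then the C4a carbanion closes ring C on the ester carbon C4.
3. Enabling feature: the oxygen on C5 of ring A sits next to fusion carbon C4a, and the ether oxygen O1 sits on the other fusion carbon C8a. In the C4a≡C8a aryne the C5 alkoxy group (helped by silicon on C8) sends the incoming oxygen to C8a and puts the carbanion on C4a, at six-ring distance from C4.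
4. C2 is set by Noyori transfer hydrogenation of a β-keto ester and is carried with retention, because its C–O bond is never broken.
5. Ring order: rings A and B are bought (phloroglucinol, 2,4-dihydroxy-5-methoxybenzaldehyde); ring C is the only ring formed (step 12).

Key step: step 12

Assumption: 2,4-dihydroxy-5-methoxybenzaldehyde is treated as purchasable (otherwise one step from 2,4,5-trimethoxybenzaldehyde with AlCl3), and the sodium dienolate in step 2 is taken to react with the facial sense of a simple Evans (Z)-enolate.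

**Route**

Step 1
Reactants: 1 (S)-4-benzyloxazolidin-2-one; 2 3-methylbut-2-enoyl chloride
Product: 4 (S)-4-benzyl-3-(3-methylbut-2-enoyl)oxazolidin-2-one, via lithium oxazolidinide 3 (not isolated)
Conditions: n-BuLi, THF, −78 °C; then 2, −78 → 0 °C
Reagents that add atoms: none
Why: N-acylation of the lithiated Evans auxiliary at low temperature is standard and avoids the vinylketene (deconjugation) pathway that amine bases open with enoyl chlorides.

Step 2
Reactants: 4 (S)-4-benzyl-3-(3-methylbut-2-enoyl)oxazolidin-2-one; 5 1-bromo-3-methylbut-2-ene (prenyl bromide)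
Product: 7 (S)-4-benzyl-3-[(S)-5-methyl-2-(prop-1-en-2-yl)hex-4-enoyl]oxazolidin-2-one, via sodium dienolate 6 (not isolated)
Conditions: NaN(SiMe3)2, THF, −78 °C; then 5, −78 → −40 °C
Reagents that add atoms: none
Why: Evans asymmetric alkylation in its deconjugative form: the chelated dienolate should react at the α-carbon on the face opposite the benzyl group, which sets the (S) centre and turns the enoyl unit into the isopropenyl group.

Step 3
Reactants: 7 (S)-4-benzyl-3-[(S)-5-methyl-2-(prop-1-en-2-yl)hex-4-enoyl]oxazolidin-2-one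
Product: 8 (S)-lavandulol, (2S)-5-methyl-2-(prop-1-en-2-yl)hex-4-en-1-ol
Conditions: LiBH4, MeOH (1 equiv), Et2O, 0 °C
Reagents that add atoms: none
Why: reductive cleavage of the N-acyl oxazolidinone with LiBH4 should give the primary alcohol without touching the α centre or the alkenes, and it returns the auxiliary.

Step 4
Reactants: 8 (S)-lavandulol
Product: 9 (S)-lavandulyl iodide, (3S)-3-(iodomethyl)-2,6-dimethylhepta-1,5-diene
Conditions: I2, PPh3, imidazole, CH2Cl2, 0 °C → rt
Reagents that add atoms: iodine, II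
Why: Appel-type iodination is an SN2 displacement at the CH2 group, so the neighbouring stereocentre is not involved.

Step 5
Reactants: 10 phloroglucinol (benzene-1,3,5-triol)
Product: 11 3,5-bis(methoxymethoxy)phenol
Conditions: MOMCl (2.0 equiv), i-Pr2NEt, DMF/CH2Cl2, 0 °C → rt
Reagents that add atoms: chloromethyl methyl ether, COCCl
Why: statistical Williamson-type acetalisation of two of three equivalent hydroxyls, with the bis-ether separated by chromatography and the mono- and tris-ethers recycled.

Step 6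
Reactants: 11 3,5-bis(methoxymethoxy)phenol
Product: 12 2,6-dibromo-3,5-bis(methoxymethoxy)phenol
Conditions: NBS (2.05 equiv), i-Pr2NH (0.2 equiv), CH2Cl2, −20 → 0 °C
Reagents that add atoms: N-bromosuccinimide, O=C1CCC(=O)N1Br
Why: amine-mediated ortho-selective bromination of phenols delivers bromine through hydrogen bonding to the OH, and the para carbon is shielded by its two flanking MOM ethers.

Step 7
Reactants: 12 2,6-dibromo-3,5-bis(methoxymethoxy)phenol
Product: 17 3,5-bis(methoxymethoxy)-2,6-bis(trimethylsilyl)phenyl trifluoromethanesulfonate, via aryl silyl ether 13 (not isolated), via lithium bromo silyl phenolate 14 (not isolated), via bromo bis-silyl ether 15 (not isolated), via lithium bis-silyl phenolate 16 (not isolated)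
Conditions: (Me3Si)2NH, THF, 65 °C, evaporate; n-BuLi, THF, −78 °C → rt; Me3SiCl, −78 °C → rt; n-BuLi, −78 °C → rt; Tf2O, −78 → 0 °C
Reagents that add atoms: hexamethyldisilazane, C[Si](C)(C)N[Si](C)(C)C; chlorotrimethylsilane, C[Si](C)(C)Cl; trifluoromethanesulfonic anhydride, O=S(=O)(OS(=O)(=O)C(F)(F)F)C(F)(F)F
Why: two rounds of the standard o-silylaryl triflate sequence (O-silylation, bromine–lithium exchange, anionic 1,3-O→C silyl shift, i.e. retro-Brook rearrangement) followed by O-triflation, the established way to 2,6-bis(silyl)aryl triflates as 3-silylaryne precursors.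

Step 8
Reactants: 18 2,4-dihydroxy-5-methoxybenzaldehyde
Product: 19 5-methoxy-2,4-bis(methoxymethoxy)benzaldehyde
Conditions: MOMCl, K2CO3, acetone, reflux
Reagents that add atoms: chloromethyl methyl ether, COCCl
Why: Williamson acetalisation of both phenols, with heating needed for the hydrogen-bonded 2-OH.

Step 9
Reactants: 19 5-methoxy-2,4-bis(methoxymethoxy)benzaldehyde; 20 ethyl diazoacetate
Product: 21 ethyl 3-[5-methoxy-2,4-bis(methoxymethoxy)phenyl]-3-oxopropanoate
Conditions: SnCl2 (10 mol %), CH2Cl2, rt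
Reagents that add atoms: none
Why: Roskamp reaction, in which SnCl2-catalysed addition of the diazo ester to the aldehyde and 1,2-hydride shift with loss of N2 give the β-keto ester in one step.

Step 10
Reactants: 21 ethyl 3-[5-methoxy-2,4-bis(methoxymethoxy)phenyl]-3-oxopropanoate
Product: 22 ethyl (S)-3-hydroxy-3-[5-methoxy-2,4-bis(methoxymethoxy)phenyl]propanoate
Conditions: RuCl(p-cymene)[(S,S)-TsDPEN] (1 mol %), HCO2H/Et3N (5:2), 35 °C
Reagents that add atoms: none
Why: Noyori asymmetric transfer hydrogenation of an aryl ketone, where the (S,S)-ligand is expected to deliver hydride as for acetophenone and give the (S)-carbinol that becomes C2.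

Step 11
Reactants: 22 ethyl (S)-3-hydroxy-3-[5-methoxy-2,4-bis(methoxymethoxy)phenyl]propanoate
Product: 23 ethyl (S)-3-[5-methoxy-2,4-bis(methoxymethoxy)phenyl]-3-[(triethylsilyl)oxy]propanoate
Conditions: Et3SiCl, imidazole, CH2Cl2, 0 °C
Reagents that add atoms: chlorotriethylsilane, CC[Si](Cl)(CC)CC
Why: silylation turns the alcohol into an aprotic, fluoride-labile source of the alkoxide for step 12.

Step 12
Reactants: 17 3,5-bis(methoxymethoxy)-2,6-bis(trimethylsilyl)phenyl trifluoromethanesulfonate; 23 ethyl (S)-3-[5-methoxy-2,4-bis(methoxymethoxy)phenyl]-3-[(triethylsilyl)oxy]propanoate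
Product: 27 (S)-2-[5-methoxy-2,4-bis(methoxymethoxy)phenyl]-5,7-bis(methoxymethoxy)-8-(trimethylsilyl)chroman-4-one, via ammonium alkoxide 24 (not isolated), via aryne 25 (not isolated), via aryl carbanion 26 (not isolated)
Conditions: 17 (1.3 equiv), Bu4N[Ph3SiF2] (2.6 equiv, slow addition), THF, −20 → 0 °C; then AcOH, −20 °C
Reagents that add atoms: none
Why: Proposed new method: fluoride removes the triethylsilyl group of 23 and the trimethylsilyl/triflate pair of 17, so that the aprotic alkoxide 24 and the aryne 25 meet in one solution; the alkoxide oxygen adds to C8a, the C4a carbanion 26 attacks the ester carbonyl and the tetrahedral intermediate expels ethoxide to give the ketone. The closest known reaction types are the fluoride-triggered annulation of arynes with salicylate esters to xanthones (phenoxide addition, then aryl anion acylation) and the O-arylation of aliphatic alcohols by arynes, and what is new is their merger on an aliphatic β-hydroxy ester. Ring C is the only ring closed, by 6-exo-trig addition of the aryl carbanion to the ester (bond C4–C4a), after the O1–C8a bond has formed intermolecularly. No new stereocentre is formed, and C2 keeps its (S) configuration because the carbinol C–O bond is never broken, which is why an aryne is used rather than a displacement at this electron-rich benzylic carbon. The step needs regioselective addition to the aryne, which the C5 alkoxy group (carbanion next to oxygen, nucleophile at the remote carbon) and the C8 silyl group (nucleophile next to silicon) both favour, and it needs acylation to beat protonation of the carbanion, which the absence of any O–H (silyl ether as alkoxide source, anhydrous fluoride) should secure. The aryne must also carry no internal trap, so the lavandulyl chain, whose alkenes would undergo an intramolecular ene reaction with the aryne, is held back until step 14 with silicon keeping its place, while slow fluoride addition at low temperature and the acid quench limit retro-aldol loss of 24 and base-induced ring opening of 27.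

Step 13
Reactants: 27 (S)-2-[5-methoxy-2,4-bis(methoxymethoxy)phenyl]-5,7-bis(methoxymethoxy)-8-(trimethylsilyl)chroman-4-one
Product: 28 (S)-8-iodo-2-[5-methoxy-2,4-bis(methoxymethoxy)phenyl]-5,7-bis(methoxymethoxy)chroman-4-one
Conditions: ICl (1.05 equiv), CH2Cl2, −78 °C
Reagents that add atoms: iodine monochloride, ICl
Why: electrophilic ipso-iododesilylation, in which attack at the silicon-bearing C8 (ortho to O1 and O7, para to O5) is favoured by the β-silicon effect, so iodine should enter only there and not at C6 or on ring B.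

Step 14
Reactants: 28 (S)-8-iodo-2-[5-methoxy-2,4-bis(methoxymethoxy)phenyl]-5,7-bis(methoxymethoxy)chroman-4-one; 9 (S)-lavandulyl iodide
Product: 30 (S)-2-[5-methoxy-2,4-bis(methoxymethoxy)phenyl]-5,7-bis(methoxymethoxy)-8-[(2R)-5-methyl-2-(prop-1-en-2-yl)hex-4-en-1-yl]chroman-4-one, via lavandulylzinc iodide 29 (not isolated)
Conditions: 9, Zn dust, LiCl, THF, 40 °C; then 28, Pd(OAc)2 (5 mol %), SPhos (10 mol %), THF/NMP, 45 °C
Reagents that add atoms: none
Why: Negishi sp3–sp2 coupling, in which the primary alkylzinc iodide (stereocentre β to zinc, hence configurationally stable; the change from S to R is only a priority change) should couple with the di-ortho-substituted aryl iodide under a bulky biarylphosphine palladium catalyst without affecting the ketone, the MOM ethers or C2.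

Step 15
Reactants: 30 (S)-2-[5-methoxy-2,4-bis(methoxymethoxy)phenyl]-5,7-bis(methoxymethoxy)-8-[(2R)-5-methyl-2-(prop-1-en-2-yl)hex-4-en-1-yl]chroman-4-one
Product: 31 (2S)-2-(2,4-dihydroxy-5-methoxyphenyl)-5,7-dihydroxy-8-[(2R)-5-methyl-2-(prop-1-en-2-yl)hex-4-en-1-yl]-2,3-dihydro-4H-chromen-4-one (CNP0323048.1)
Conditions: HCl (3 M in MeOH), MeOH, 0 → 40 °C
Reagents that add atoms: none
Why: acid-catalysed transacetalisation to methanol should remove all four MOM groups under base-free conditions that do not open the flavanone ring and are mild enough for prenyl-type side chains.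

**Compound list**
1 | (S)-4-benzyloxazolidin-2-one | O=C1N[C@@H](Cc2ccccc2)CO1 | starting material
2 | 3-methylbut-2-enoyl chloride | CC(C)=CC(=O)Cl | starting material
3 | lithium (S)-4-benzyl-2-oxooxazolidin-3-ide | [Li+].O=C1[N-][C@@H](Cc2ccccc2)CO1 | intermediate
4 | (S)-4-benzyl-3-(3-methylbut-2-enoyl)oxazolidin-2-one | CC(C)=CC(=O)N1[C@@H](Cc2ccccc2)COC1=O | intermediate
5 | 1-bromo-3-methylbut-2-ene | CC(C)=CCBr | starting material
6 | sodium 1-[(S)-4-benzyl-2-oxooxazolidin-3-yl]-3-methylbuta-1,3-dien-1-olate | [Na+].C=C(C)C=C([O-])N1[C@@H](Cc2ccccc2)COC1=O | intermediate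
7 | (S)-4-benzyl-3-[(S)-5-methyl-2-(prop-1-en-2-yl)hex-4-enoyl]oxazolidin-2-one | C=C(C)[C@H](CC=C(C)C)C(=O)N1[C@@H](Cc2ccccc2)COC1=O | intermediate
8 | (S)-lavandulol, (2S)-5-methyl-2-(prop-1-en-2-yl)hex-4-en-1-ol | C=C(C)[C@H](CC=C(C)C)CO | intermediate
9 | (S)-lavandulyl iodide, (3S)-3-(iodomethyl)-2,6-dimethylhepta-1,5-diene | C=C(C)[C@H](CC=C(C)C)CI | intermediate
10 | phloroglucinol | Oc1cc(O)cc(O)c1 | starting material
11 | 3,5-bis(methoxymethoxy)phenol | COCOc1cc(O)cc(OCOC)c1 | intermediate
12 | 2,6-dibromo-3,5-bis(methoxymethoxy)phenol | Oc1c(Br)c(OCOC)cc(OCOC)c1Br | intermediate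
13 | [2,6-dibromo-3,5-bis(methoxymethoxy)phenoxy]trimethylsilane | C[Si](C)(C)Oc1c(Br)c(OCOC)cc(OCOC)c1Br | intermediate
14 | lithium 2-bromo-3,5-bis(methoxymethoxy)-6-(trimethylsilyl)phenolate | [Li+].[O-]c1c(Br)c(OCOC)cc(OCOC)c1[Si](C)(C)C | intermediate
15 | [2-bromo-3,5-bis(methoxymethoxy)-6-(trimethylsilyl)phenoxy]trimethylsilane | C[Si](C)(C)Oc1c(Br)c(OCOC)cc(OCOC)c1[Si](C)(C)C | intermediate
16 | lithium 3,5-bis(methoxymethoxy)-2,6-bis(trimethylsilyl)phenolate | [Li+].[O-]c1c([Si](C)(C)C)c(OCOC)cc(OCOC)c1[Si](C)(C)C | intermediate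
17 | 3,5-bis(methoxymethoxy)-2,6-bis(trimethylsilyl)phenyl trifluoromethanesulfonate | C[Si](C)(C)c1c(OCOC)cc(OCOC)c([Si](C)(C)C)c1OS(=O)(=O)C(F)(F)F | intermediate
18 | 2,4-dihydroxy-5-methoxybenzaldehyde | O=Cc1cc(OC)c(O)cc1O | starting material
19 | 5-methoxy-2,4-bis(methoxymethoxy)benzaldehyde | O=Cc1cc(OC)c(OCOC)cc1OCOC | intermediate
20 | ethyl diazoacetate | CCOC(=O)C=[N+]=[N-] | starting material
21 | ethyl 3-[5-methoxy-2,4-bis(methoxymethoxy)phenyl]-3-oxopropanoate | CCOC(=O)CC(=O)c1cc(OC)c(OCOC)cc1OCOC | intermediate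
22 | ethyl (S)-3-hydroxy-3-[5-methoxy-2,4-bis(methoxymethoxy)phenyl]propanoate | CCOC(=O)C[C@H](O)c1cc(OC)c(OCOC)cc1OCOC | intermediate
23 | ethyl (S)-3-[5-methoxy-2,4-bis(methoxymethoxy)phenyl]-3-[(triethylsilyl)oxy]propanoate | CCOC(=O)C[C@H](O[Si](CC)(CC)CC)c1cc(OC)c(OCOC)cc1OCOC | intermediate
24 | tetrabutylammonium (S)-3-ethoxy-1-[5-methoxy-2,4-bis(methoxymethoxy)phenyl]-3-oxopropan-1-olate | CCOC(=O)C[C@H]([O-])c1cc(OC)c(OCOC)cc1OCOC.CCCC[N+](CCCC)(CCCC)CCCC | intermediate
25 | 3,5-bis(methoxymethoxy)-6-(trimethylsilyl)benzyne (1,2-didehydrobenzene) | COCOC1=CC(OCOC)=C([Si](C)(C)C)C#C1 | intermediate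
26 | tetrabutylammonium salt of the C4a aryl carbanion, 2-{(S)-3-ethoxy-1-[5-methoxy-2,4-bis(methoxymethoxy)phenyl]-3-oxopropoxy}-4,6-bis(methoxymethoxy)-3-(trimethylsilyl)benzen-1-ide | CCOC(=O)C[C@H](Oc1[c-]c(OCOC)cc(OCOC)c1[Si](C)(C)C)c1cc(OC)c(OCOC)cc1OCOC.CCCC[N+](CCCC)(CCCC)CCCC | intermediate
27 | (S)-2-[5-methoxy-2,4-bis(methoxymethoxy)phenyl]-5,7-bis(methoxymethoxy)-8-(trimethylsilyl)chroman-4-one | C[Si](C)(C)c1c(OCOC)cc(OCOC)c2c1O[C@H](c1cc(OC)c(OCOC)cc1OCOC)CC2=O | intermediate
28 | (S)-8-iodo-2-[5-methoxy-2,4-bis(methoxymethoxy)phenyl]-5,7-bis(methoxymethoxy)chroman-4-one | Ic1c(OCOC)cc(OCOC)c2c1O[C@H](c1cc(OC)c(OCOC)cc1OCOC)CC2=O | intermediate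
29 | (S)-lavandulylzinc iodide, [(2S)-5-methyl-2-(prop-1-en-2-yl)hex-4-en-1-yl]zinc iodide | C=C(C)[C@H](CC=C(C)C)C[Zn]I | intermediate
30 | (S)-2-[5-methoxy-2,4-bis(methoxymethoxy)phenyl]-5,7-bis(methoxymethoxy)-8-[(2R)-5-methyl-2-(prop-1-en-2-yl)hex-4-en-1-yl]chroman-4-one | C=C(C)[C@H](CC=C(C)C)Cc1c(OCOC)cc(OCOC)c2c1O[C@H](c1cc(OC)c(OCOC)cc1OCOC)CC2=O | intermediate
31 | (2S)-2-(2,4-dihydroxy-5-methoxyphenyl)-5,7-dihydroxy-8-[(2R)-5-methyl-2-(prop-1-en-2-yl)hex-4-en-1-yl]-2,3-dihydro-4H-chromen-4-one | C=C(C)[C@H](CC=C(C)C)Cc1c(O)cc(O)c2c1O[C@H](c1cc(OC)c(O)cc1O)CC2=O | target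

**Summary**
Total step count: 15. Longest linear sequence: 8 steps (18 → 19 → 21 → 22 → 23 → 27 → 28 → 30 → 31; steps 8–15).

Steps most likely to fail:

1. Step 12 (proposed new method). The alkoxide may add too slowly to the aryne carbon flanked by silicon, or at the wrong terminus. The free alkoxide may be lost by retro-aldol or elimination before it meets the aryne. The carbanion may be protonated instead of acylated, or the product may ring-open under base with loss of configuration at C2. The fallback uses known chemistry, sets out from 21 and 11 and comes back at 30. Ketone 21 is reduced with the enantiomeric catalyst RuCl(p-cymene)[(R,R)-TsDPEN] to ethyl (R)-3-hydroxy-3-[5-methoxy-2,4-bis(methoxymethoxy)phenyl]propanoate F1. Phenol 11 is monobrominated (NBS, 1 equiv, CH2Cl2, −78 °C) to 2-bromo-3,5-bis(methoxymethoxy)phenol F2. Mitsunobu etherification of F2 with F1 (PPh3, diisopropyl azodicarboxylate, toluene, 0 °C) should give, with inversion, ethyl (S)-3-[2-bromo-3,5-bis(methoxymethoxy)phenoxy]-3-[5-methoxy-2,4-bis(methoxymethoxy)phenyl]propanoate F3. Saponification (LiOH, THF/H2O) gives (S)-3-[2-bromo-3,5-bis(methoxymethoxy)phenoxy]-3-[5-methoxy-2,4-bis(methoxymethoxy)phenyl]propanoic acid F4. Friedel–Crafts cycloacylation through the mixed anhydride (trifluoroacetic anhydride, 2,6-di-tert-butylpyridine, CH2Cl2, 0 °C) can only close at the free ortho carbon and should give (S)-8-bromo-2-[5-methoxy-2,4-bis(methoxymethoxy)phenyl]-5,7-bis(methoxymethoxy)chroman-4-one F5. Negishi coupling of F5 with 29 under the conditions of step 14 then gives 30.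

2. Step 14. Oxidative addition and transmetalation at the di-ortho-substituted C8 may be slow, so that reduction of the C–I bond takes over. The fallback replaces the organozinc route by a nickel-catalysed reductive cross-electrophile coupling of the two iodides (NiI2, 4,4′-dimethoxy-2,2′-bipyridine, Zn, NaI, pyridine, DMPU, 60 °C), in which an alkyl radical from 9 is captured by an arylnickel species. It sets out from 28 and 9 and comes back at 30 without new compounds.

3. Step 15. Acid may protonate the lavandulyl alkenes, with cyclisation onto the 7-hydroxyl, before all four MOM groups are gone. The fallback moves the acid step ahead of the alkenes; it sets out from 28 and comes back at 31. Iodide 28 is deprotected (HCl, MeOH, 40 °C) to (S)-2-(2,4-dihydroxy-5-methoxyphenyl)-5,7-dihydroxy-8-iodochroman-4-one F6. Acetylation (Ac2O, pyridine, 0 °C) gives (S)-4-[5,7-diacetoxy-8-iodo-4-oxochroman-2-yl]-6-methoxy-1,3-phenylene diacetate F7. Negishi coupling with 29 as in step 14 gives the lavandulyl tetraacetate, (S)-4-{5,7-diacetoxy-8-[(2R)-5-methyl-2-(prop-1-en-2-yl)hex-4-en-1-yl]-4-oxochroman-2-yl}-6-methoxy-1,3-phenylene diacetate F8. Near-neutral deacetylation (NH4OAc, MeOH/H2O, rt) then gives 31.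

**Further compounds**
F1 | step 12 | ethyl (R)-3-hydroxy-3-[5-methoxy-2,4-bis(methoxymethoxy)phenyl]propanoate | CCOC(=O)C[C@@H](O)c1cc(OC)c(OCOC)cc1OCOC
F2 | step 12 | 2-bromo-3,5-bis(methoxymethoxy)phenol | Oc1cc(OCOC)cc(OCOC)c1Br
F3 | step 12 | ethyl (S)-3-[2-bromo-3,5-bis(methoxymethoxy)phenoxy]-3-[5-methoxy-2,4-bis(methoxymethoxy)phenyl]propanoate | CCOC(=O)C[C@H](Oc1cc(OCOC)cc(OCOC)c1Br)c1cc(OC)c(OCOC)cc1OCOC
F4 | step 12 | (S)-3-[2-bromo-3,5-bis(methoxymethoxy)phenoxy]-3-[5-methoxy-2,4-bis(methoxymethoxy)phenyl]propanoic acid | OC(=O)C[C@H](Oc1cc(OCOC)cc(OCOC)c1Br)c1cc(OC)c(OCOC)cc1OCOC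
F5 | step 12 | (S)-8-bromo-2-[5-methoxy-2,4-bis(methoxymethoxy)phenyl]-5,7-bis(methoxymethoxy)chroman-4-one | Brc1c(OCOC)cc(OCOC)c2c1O[C@H](c1cc(OC)c(OCOC)cc1OCOC)CC2=O
F0 | step 14 | none | none
F6 | step 15 | (S)-2-(2,4-dihydroxy-5-methoxyphenyl)-5,7-dihydroxy-8-iodochroman-4-one | Ic1c(O)cc(O)c2c1O[C@H](c1cc(OC)c(O)cc1O)CC2=O
F7 | step 15 | (S)-4-[5,7-diacetoxy-8-iodo-4-oxochroman-2-yl]-6-methoxy-1,3-phenylene diacetate | Ic1c(OC(C)=O)cc(OC(C)=O)c2c1O[C@H](c1cc(OC)c(OC(C)=O)cc1OC(C)=O)CC2=O
F8 | step 15 | (S)-4-{5,7-diacetoxy-8-[(2R)-5-methyl-2-(prop-1-en-2-yl)hex-4-en-1-yl]-4-oxochroman-2-yl}-6-methoxy-1,3-phenylene diacetate | C=C(C)[C@H](CC=C(C)C)Cc1c(OC(C)=O)cc(OC(C)=O)c2c1O[C@H](c1cc(OC)c(OC(C)=O)cc1OC(C)=O)CC2=O
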